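**Plan**

- Labdane numbering is used, with β defined as the face of the C10 methyl (C20). The target is (5S,7R,8R,9R,10S,13R)-7β-hydroxy-6-oxo-9α,13-epoxylabdan-15,16-olide.
- Retrosynthetic cuts, in order: C7–OH (enolate oxidation); the lactone C15–O–C16 oxygen (Baeyer–Villiger); the two C–C bonds of a spiro cyclobutanone on C13 (ketene [2+2]); C13=CH2 (lactone methylenation); then C7–C8 and C9–C10 of ring B (Diels–Alder).
- Enabling feature: ring B carries the C6 ketone and the contiguous stereocentres C8 (CHMe), C9 (spiro C–O) and C10 (CMe). Read as its C5=C6 silyl enol ether, ring B is the retron of a 2-silyloxydiene C10=C5–C6=C7 and a C8=C9 dienophile, the exocyclic alkene of a γ-ethylidenebutenolide whose ring later becomes the tetrahydrofuran.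
- Forward order: ring A comes from β-cyclocitral and the five-membered oxygen ring from 4-bromofuran-2(5H)-one; ring B closes in the cycloaddition; the spiro lactone ring is grown last on C13 through a cyclobutanone.
- Stereochemistry: C8/C9 from the Z alkene; C9/C10 from the oxygen-endo transition state, enforced by a removable bromine on C11 that also blocks the endocyclic alkene; absolute sense from a chiral oxazaborolidinium. C5 is set by α-face protonation (trans-decalin), C13 by a chiral phosphoric acid in the Baeyer–Villiger step, and C7 by enolate oxidation anti to the axial C9–O bond.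

Key step: step 5

Remark: the (S)-oxazaborolidinium is assumed to deliver the drawn absolute configuration; if a test reaction shows the opposite sense, the mirror-image catalyst is used. The phosphoric acid enantiomer is chosen, by a test reaction, to deliver the 13R centre. 4-Bromofuran-2(5H)-one is taken as a commercial material.

**Route**

Step 1
Reactants: 1 β-cyclocitral
Product: 2 1-(2,6,6-trimethylcyclohex-1-en-1-yl)ethan-1-ol (racemic)
Conditions: MeMgBr, THF, 0 °C; aqueous work-up
Reagents that add atoms: methylmagnesium bromide, C[Mg]Br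
Why: Grignard 1,2-addition to a non-enolisable aldehyde supplies the carbon that becomes C7; the carbinol centre is removed in step 2, so its configuration is immaterial.

Step 2
Reactants: 2 1-(2,6,6-trimethylcyclohex-1-en-1-yl)ethan-1-ol
Product: 3 1-(2,6,6-trimethylcyclohex-1-en-1-yl)ethan-1-one
Conditions: (nPr4N)RuO4 (5 mol%), N-methylmorpholine N-oxide, 4 Å molecular sieves, CH2Cl2, rt
Reagents that add atoms: none
Why: catalytic perruthenate oxidation of a secondary allylic alcohol under neutral conditions should give the methyl ketone without moving the tetrasubstituted alkene.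

Step 3
Reactants: 3 1-(2,6,6-trimethylcyclohex-1-en-1-yl)ethan-1-one
Product: 4 tert-butyldimethyl{[1-(2,6,6-trimethylcyclohex-1-en-1-yl)ethenyl]oxy}silane
Conditions: TBSOTf, Et3N, CH2Cl2, 0 °C
Reagents that add atoms: tert-butyldimethylsilyl trifluoromethanesulfonate, CC(C)(C)[Si](C)(C)OS(=O)(=O)C(F)(F)F
Why: soft enolisation of a methyl ketone with a silyl triflate and an amine removes a proton from the unhindered CH3 and should give the cross-conjugated 2-silyloxydiene, the standard way to such dienes.

Step 4
Reactants: 5 4-bromofuran-2(5H)-one; 6 acetaldehyde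
Product: 9 (Z)-4-bromo-5-ethylidenefuran-2(5H)-one, via silyloxyfuran 7 (not isolated), via silyl aldol 8 (not isolated)
Conditions: TBSOTf, iPr2NEt, CH2Cl2, 0 °C; MeCHO, −78 °C; then DBU, −78 °C to rt
Reagents that add atoms: none
Why: a one-pot vinylogous Mukaiyama aldol addition of the in situ 2-silyloxyfuran through C5, followed by E1cB loss of silanolate, should give the γ-ylidenebutenolide, the Z isomer being favoured because the methyl group avoids the C4 bromine.

Step 5
Reactants: 4 tert-butyldimethyl{[1-(2,6,6-trimethylcyclohex-1-en-1-yl)ethenyl]oxy}silane; 9 (Z)-4-bromo-5-ethylidenefuran-2(5H)-one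
Product: 10 (8R,9R,10S)-11-bromo-6-(tert-butyldimethylsilyloxy)-14,15,16-trinorlabda-5,11-dien-13,9-olide (spiro bromobutenolide; C8 methyl and C9 oxygen α; C11 and C10 methyl β)
Conditions: 9 (1 equiv), 4 (1.5 equiv), (S)-3,3-diphenyl-1-(o-tolyl)tetrahydro-1H,3H-pyrrolo[1,2-c][1,3,2]oxazaborole protonated with HN(SO2CF3)2 (20 mol%), CH2Cl2, −40 to 0 °C
Reagents that add atoms: none
Why: Proposed new method: the oxazaborolidinium binds the lactone carbonyl of 9 and lowers the LUMO of the dienyl lactone, so that the nucleophilic terminus C7 of silyloxydiene 4 bonds to the δ-carbon C8 while the tetrasubstituted terminus C10 closes onto C9 in a concerted but strongly asynchronous [4+2] cycloaddition (at its stepwise limit a vinylogous Mukaiyama–Michael addition followed by collapse of the boron furanolate onto the silyloxyallyl cation). The closest known reaction types are Diels–Alder additions of 2-silyloxydienes to unsaturated esters and lactones under cationic oxazaborolidine catalysis and thermal cycloadditions of γ-alkylidenebutenolides at the exocyclic alkene; joining two fully substituted carbons (C9–C10) in this way has no precedent. Ring B is closed in the intermolecular [4+2] mode, both σ-bonds forming suprafacially on each partner (a 6-endo closure of C9 onto C10 if the process is stepwise). C8 and C9 are set relative to each other by the Z geometry of the alkene (methyl cis to the ring oxygen); C9 relative to C10 by the transition state with the ring oxygen endo and C11 exo, which the C11 bromine enforces because in the opposite orientation it would collide with the C4 gem-dimethyl group; the absolute sense by the catalyst, which shields one face of the bound dienophile. Site selectivity for the exocyclic over the endocyclic alkene is secured by the bromine on C11, which blocks the β-carbon, and regioselectivity by the 2-silyloxy group, which makes C7 the nucleophilic end.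

Step 6
Reactants: 10 (8R,9R,10S)-11-bromo-6-(tert-butyldimethylsilyloxy)-14,15,16-trinorlabda-5,11-dien-13,9-olide
Product: 12 (8R,9R,10S)-6-(tert-butyldimethylsilyloxy)-14,15,16-trinorlabd-5-en-13,9-olide, via butenolide 11 (not isolated)
Conditions: H2 (1 atm), Pd/C (10%), Et3N, EtOAc, rt
Reagents that add atoms: none
Why: heterogeneous hydrogenation should first hydrogenolyse the activated vinylic C–Br bond of the β-bromo enoate and then saturate the disubstituted butenolide alkene, while the shielded tetrasubstituted silyl enol ether is not reduced and Et3N traps HBr so that it is not hydrolysed; no stereocentre is formed.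

Step 7
Reactants: 12 (8R,9R,10S)-6-(tert-butyldimethylsilyloxy)-14,15,16-trinorlabd-5-en-13,9-olide
Product: 13 (8R,9R,10S)-6-(tert-butyldimethylsilyloxy)-9,13-epoxy-15,16-dinorlabda-5,13-diene (spiro 2-methylenetetrahydrofuran)
Conditions: Cp2TiMe2, toluene, 70 °C, dark
Reagents that add atoms: dimethyltitanocene, C[Ti](C)(C1C=CC=C1)C1C=CC=C1
Why: Petasis methylenation converts a lactone carbonyl into the exocyclic enol ether through Cp2Ti=CH2 under non-basic conditions, and the C6 ketone cannot compete because the cycloaddition left it masked as the silyl enol ether.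

Step 8
Reactants: 13 (8R,9R,10S)-6-(tert-butyldimethylsilyloxy)-9,13-epoxy-15,16-dinorlabda-5,13-diene
Product: 15 (8R,9R,10S)-6-(tert-butyldimethylsilyloxy)-9,13-epoxy-15,16-cyclolabd-5-en-15-one (spiro cyclobutanone on C13), via dichlorocyclobutanone 14 (not isolated)
Conditions: Cl3CCOCl, Zn–Cu couple, Et2O–DME, 0 °C to rt; filter; then Zn, AcOH, TMEDA, EtOH, 0 °C to rt
Reagents that add atoms: trichloroacetyl chloride, ClC(Cl)(Cl)C(Cl)=O
Why: [2+2] cycloaddition of dichloroketene with the electron-rich 1,1-disubstituted enol ether (ketene carbonyl carbon to the CH2 terminus) should be far faster than with the buried silyl enol ether, and zinc dechlorination then removes both chlorines and with them the C13 stereocentre, so the facial course of the cycloaddition does not matter.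

Step 9
Reactants: 15 (8R,9R,10S)-6-(tert-butyldimethylsilyloxy)-9,13-epoxy-15,16-cyclolabd-5-en-15-one
Product: 16 (5S,8R,9R,10S)-9,13-epoxy-15,16-cyclolabdane-6,15-dione
Conditions: Bu4NF, AcOH, THF, 0 °C
Reagents that add atoms: none
Why: buffered fluoride cleaves the silyl enol ether, and protonation at C5 on the α-face, opposite the axial C10 and C4 methyl groups, should give the trans-fused decalone, which is also the thermodynamically preferred ring fusion.

Step 10
Reactants: 16 (5S,8R,9R,10S)-9,13-epoxy-15,16-cyclolabdane-6,15-dione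
Product: 17 (5S,8R,9R,10S,13R)-6-oxo-9,13-epoxylabdan-15,16-olide
Conditions: 3,3'-bis(2,4,6-triisopropylphenyl)-5,5',6,6',7,7',8,8'-octahydro-1,1'-binaphthyl-2,2'-diyl hydrogen phosphate (10 mol%; the enantiomer that gives the 13R lactone), 30% aq. H2O2, CHCl3, −40 °C
Reagents that add atoms: hydrogen peroxide, OO
Why: in this catalytic asymmetric Baeyer–Villiger desymmetrisation of a prochiral cyclobutanone only the strained four-membered ketone reacts (the hindered C6 ketone does not), and the chiral phosphate bound to the Criegee adduct should select migration of the CH2 on the C8 side of the tetrahydrofuran, which becomes C16 and sets C13 as R.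

Step 11
Reactants: 17 (5S,8R,9R,10S,13R)-6-oxo-9,13-epoxylabdan-15,16-olide
Product: 19 (5S,7R,8R,9R,10S,13R)-7-hydroxy-6-oxo-9,13-epoxylabdan-15,16-olide, via sodium enolate 18 (not isolated)
Conditions: NaN(SiMe3)2 (1.05 equiv), THF, −78 °C; then 2-(phenylsulfonyl)-3-phenyloxaziridine, −78 °C; AcOH quench
Reagents that add atoms: 2-(phenylsulfonyl)-3-phenyloxaziridine, O=S(=O)(c1ccccc1)N1OC1c1ccccc1
Why: the hindered amide base should remove the axial 7α-proton of the ketone faster than the less acidic lactone α-protons (C5–H is buried between C4 and C10), and N-sulfonyloxaziridine hydroxylation of the enolate at C7 on the β-face, anti to the axial C9–O bond, gives the equatorial 7β-alcohol trans to the C8 methyl.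

**Compound list**

1 | β-cyclocitral (2,6,6-trimethylcyclohex-1-ene-1-carbaldehyde) | CC1=C(C=O)C(C)(C)CCC1 | starting material
2 | 1-(2,6,6-trimethylcyclohex-1-en-1-yl)ethan-1-ol (racemic) | CC(O)C1=C(C)CCCC1(C)C | intermediate
3 | 1-(2,6,6-trimethylcyclohex-1-en-1-yl)ethan-1-one | CC(=O)C1=C(C)CCCC1(C)C | intermediate
4 | tert-butyldimethyl{[1-(2,6,6-trimethylcyclohex-1-en-1-yl)ethenyl]oxy}silane (2-silyloxydiene) | C=C(O[Si](C)(C)C(C)(C)C)C1=C(C)CCCC1(C)C | intermediate
5 | 4-bromofuran-2(5H)-one | O=C1C=C(Br)CO1 | starting material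
6 | acetaldehyde | CC=O | starting material
7 | 4-bromo-2-(tert-butyldimethylsilyloxy)furan (formed in the flask) | CC(C)(C)[Si](C)(C)Oc1cc(Br)co1 | intermediate
8 | 4-bromo-5-[1-(tert-butyldimethylsilyloxy)ethyl]furan-2(5H)-one (diastereomer mixture; formed in the flask) | CC(O[Si](C)(C)C(C)(C)C)C1OC(=O)C=C1Br | intermediate
9 | (Z)-4-bromo-5-ethylidenefuran-2(5H)-one | C/C=C1/C(Br)=CC(=O)O1 | intermediate
10 | (8R,9R,10S)-11-bromo-6-(tert-butyldimethylsilyloxy)-14,15,16-trinorlabda-5,11-dien-13,9-olide | C[C@@H]1CC(O[Si](C)(C)C(C)(C)C)=C2C(C)(C)CCC[C@]2(C)[C@@]12C(Br)=CC(=O)O2 | intermediate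
11 | (8R,9S,10S)-6-(tert-butyldimethylsilyloxy)-14,15,16-trinorlabda-5,11-dien-13,9-olide (10 without bromine; same spatial arrangement; formed in the flask) | C[C@@H]1CC(O[Si](C)(C)C(C)(C)C)=C2C(C)(C)CCC[C@]2(C)[C@@]12C=CC(=O)O2 | intermediate
12 | (8R,9R,10S)-6-(tert-butyldimethylsilyloxy)-14,15,16-trinorlabd-5-en-13,9-olide | C[C@@H]1CC(O[Si](C)(C)C(C)(C)C)=C2C(C)(C)CCC[C@]2(C)[C@@]12CCC(=O)O2 | intermediate
13 | (8R,9R,10S)-6-(tert-butyldimethylsilyloxy)-9,13-epoxy-15,16-dinorlabda-5,13-diene | C[C@@H]1CC(O[Si](C)(C)C(C)(C)C)=C2C(C)(C)CCC[C@]2(C)[C@@]12CCC(=C)O2 | intermediate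
14 | (8R,9R,10S)-14,14-dichloro-6-(tert-butyldimethylsilyloxy)-9,13-epoxy-15,16-cyclolabd-5-en-15-one (C13 epimers; formed in the flask) | C[C@@H]1CC(O[Si](C)(C)C(C)(C)C)=C2C(C)(C)CCC[C@]2(C)[C@@]12CCC3(CC(=O)C3(Cl)Cl)O2 | intermediate
15 | (8R,9R,10S)-6-(tert-butyldimethylsilyloxy)-9,13-epoxy-15,16-cyclolabd-5-en-15-one | C[C@@H]1CC(O[Si](C)(C)C(C)(C)C)=C2C(C)(C)CCC[C@]2(C)[C@@]12CCC3(CC(=O)C3)O2 | intermediate
16 | (5S,8R,9R,10S)-9,13-epoxy-15,16-cyclolabdane-6,15-dione | C[C@@H]1CC(=O)[C@H]2C(C)(C)CCC[C@]2(C)[C@@]12CCC3(CC(=O)C3)O2 | intermediate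
17 | (5S,8R,9R,10S,13R)-6-oxo-9,13-epoxylabdan-15,16-olide | C[C@@H]1CC(=O)[C@H]2C(C)(C)CCC[C@]2(C)[C@@]12CC[C@@]1(COC(=O)C1)O2 | intermediate
18 | sodium C6=C7 enolate of 17 (formed in the flask) | C[C@@H]1C=C([O-])[C@H]2C(C)(C)CCC[C@]2(C)[C@@]12CC[C@@]1(COC(=O)C1)O2.[Na+] | intermediate
19 | (5S,7R,8R,9R,10S,13R)-7-hydroxy-6-oxo-9,13-epoxylabdan-15,16-olide | C[C@@H]1[C@@H](O)C(=O)[C@H]2C(C)(C)CCC[C@]2(C)[C@@]12CC[C@@]1(COC(=O)C1)O2 | target

**Step count**

Total: 11 steps. Longest linear sequence: 10 steps (steps 1–3 and 5–11, from β-cyclocitral).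

**Steps most likely to fail**

1. Step 5 (proposed new method). The cycloaddition may not take place at all because two fully substituted carbons must be joined. The strong Lewis acid may protodesilylate the diene. Addition may occur through the C11-endo orientation. Enantiofacial discrimination may be poor because the catalyst sits far from the reacting alkene.

   Fallback, setting out from 4 and returning at 12: the vinylogous lactone is exchanged for a directly conjugated captodative enal, a dienophile class for which cationic oxazaborolidine catalysis is established. Butanal is α-benzoyloxylated (dibenzoyl peroxide, pyrrolidine-type amine catalyst) to 2-(benzoyloxy)butanal F1 and dehydrogenated with 2-iodoxybenzoic acid in DMSO to (Z)-2-(benzoyloxy)but-2-enal F2. Cycloaddition of 4 with F2 under the same catalyst, with the α-oxygen endo and the formyl group exo as is usual for α-substituted enals, should give the formyl benzoate F3 with the C8, C9 and C10 configuration of 10. Wittig olefination (Ph3P=CHCO2Me, toluene, 80 °C) would give the enoate F4 and hydrogenation (H2, Pd/C, EtOAc) the saturated ester F5. K2CO3 in MeOH at 0 °C then removes the benzoate and closes the γ-lactone, which is 12.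

2. Step 10. The chiral acid may discriminate poorly between the two diastereotopic methylene groups, because the existing stereocentres are remote or mismatched with the catalyst. The acid may also open the β-alkoxycyclobutanone.

   Fallback, setting out from 16 and returning at 17: group selection is given up in favour of separation and thermodynamic recycling. An ordinary Baeyer–Villiger oxidation (mCPBA, NaHCO3, CH2Cl2, 0 °C) gives 17 together with its C13 epimer F6, and the two are separated by chromatography. F6 is treated with catalytic KOtBu in tBuOH–THF, which opens it by E1cB (retro-oxa-Michael) to the hydroxy butenolide F7. F7 recloses by oxa-Michael addition to a mixture of 17 and F6, which is separated again and recycled.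

3. Step 11. The oxidant may approach from the α-face and give the axial 7α-ketol. The base may deprotonate the lactone, followed by β-elimination of the C9 oxygen and loss of the C13 configuration.

   Fallback, setting out from 17 and returning at 19: strong base is avoided and the C7 configuration is set thermodynamically. Soft enolisation (TMSOTf, Et3N, CH2Cl2, −78 to 0 °C), which leaves the lactone untouched, gives the C6=C7 trimethylsilyl enol ether F8. Rubottom oxidation with dimethyldioxirane in acetone, expected on the α-face because the β-face of C6 is screened by the axial C4 and C10 methyls, gives the 7α-silyloxy ketone F9. Dilute aqueous HCl in THF releases the axial 7α-ketol F10. Catalytic DBU in CH2Cl2 then equilibrates F10 through the enediol, which is reprotonated at the accessible C7, to the equatorial 7β-ketol 19.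

**Further compounds**

F1 | step 5 | 2-(benzoyloxy)butanal (racemic) | CCC(OC(=O)c1ccccc1)C=O
F2 | step 5 | (Z)-2-(benzoyloxy)but-2-enal | C/C=C(/C=O)OC(=O)c1ccccc1
F3 | step 5 | (8R,9R,10S)-9-(benzoyloxy)-6-(tert-butyldimethylsilyloxy)-12,13,14,15,16-pentanorlabd-5-en-11-al | C[C@@H]1CC(O[Si](C)(C)C(C)(C)C)=C2C(C)(C)CCC[C@]2(C)[C@]1(C=O)OC(=O)c1ccccc1
F4 | step 5 | methyl (8R,9S,10S,11E)-9-(benzoyloxy)-6-(tert-butyldimethylsilyloxy)-14,15,16-trinorlabda-5,11-dien-13-oate | C[C@@H]1CC(O[Si](C)(C)C(C)(C)C)=C2C(C)(C)CCC[C@]2(C)[C@]1(/C=C/C(=O)OC)OC(=O)c1ccccc1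
F5 | step 5 | methyl (8R,9R,10S)-9-(benzoyloxy)-6-(tert-butyldimethylsilyloxy)-14,15,16-trinorlabd-5-en-13-oate | C[C@@H]1CC(O[Si](C)(C)C(C)(C)C)=C2C(C)(C)CCC[C@]2(C)[C@]1(CCC(=O)OC)OC(=O)c1ccccc1
F6 | step 10 | (5S,8R,9R,10S,13S)-6-oxo-9,13-epoxylabdan-15,16-olide (C13 epimer of 17) | C[C@@H]1CC(=O)[C@H]2C(C)(C)CCC[C@]2(C)[C@@]12CC[C@]1(COC(=O)C1)O2
F7 | step 10 | (5S,8R,9R,10S)-9-hydroxy-6-oxolabd-13-en-15,16-olide | C[C@@H]1CC(=O)[C@H]2C(C)(C)CCC[C@]2(C)[C@@]1(O)CCC1=CC(=O)OC1
F8 | step 11 | (5S,8R,9R,10S,13R)-6-(trimethylsilyloxy)-9,13-epoxylabd-6-en-15,16-olide | C[C@@H]1C=C(O[Si](C)(C)C)[C@H]2C(C)(C)CCC[C@]2(C)[C@@]12CC[C@@]1(COC(=O)C1)O2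
F9 | step 11 | (5S,7S,8R,9R,10S,13R)-6-oxo-7-(trimethylsilyloxy)-9,13-epoxylabdan-15,16-olide | C[C@@H]1[C@H](O[Si](C)(C)C)C(=O)[C@H]2C(C)(C)CCC[C@]2(C)[C@@]12CC[C@@]1(COC(=O)C1)O2
F10 | step 11 | (5S,7S,8R,9R,10S,13R)-7-hydroxy-6-oxo-9,13-epoxylabdan-15,16-olide (C7 epimer of 19) | C[C@@H]1[C@H](O)C(=O)[C@H]2C(C)(C)CCC[C@]2(C)[C@@]12CC[C@@]1(COC(=O)C1)O2
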